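The numbering is lignan style: C7 is the carbinol carbon, C8 the oxolane carbon bearing it, C8' the oxolane carbon bearing the benzyl arm, C7' the benzylic CH2, and C9/C9' the two OCH2 groups.
The retrosynthesis removes the two O-benzyl groups, then cuts the C7'–aryl bond (alkyl bromide plus aryl bromide). It next takes C7 back to a ketone and C7' to CO2H, and last cuts the aromatic C1–C7 bond, which gives an arylzinc and a meso anhydride.
The enabling feature is that oxolane carbons C8 and C8' each carry one exocyclic carbon (C7, C7'). Stripped of aryl groups and raised to the carboxyl level, the two arms are mirror images when set cis. They can be tied into a temporary five-membered anhydride ring cis-fused to the oxolane ring (achiral 3,7-dioxabicyclo[3.3.0]octane-2,4-dione).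
In the forward direction the oxolane ring comes from hydrogenation of furan-3,4-dicarboxylic acid, the anhydride ring is closed, and the arylation opens it for good. One aryl bromide (2) supplies both aryl groups.
C8' is set by the chiral rhodium catalyst through its choice between enantiotopic carbonyls, C8 by base equilibration to trans relative to C8', and C7 by catalyst-controlled transfer hydrogenation.

Key step: step 4

Assumption: induction by the chiral ligand on the oxa-bicyclic anhydride is expected by analogy with carbocyclic meso succinic anhydrides. The ligand enantiomer (both are available from the tartrates) is chosen to deliver the drawn configuration of the keto acid.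

Step 1
Reactants: 1 4-bromo-2-methoxyphenol
Product: 2 1-(benzyloxy)-4-bromo-2-methoxybenzene
Conditions: BnBr, K2CO3, DMF, rt
Reagents that add atoms: benzyl bromide, BrCc1ccccc1
Why: Williamson ether synthesis in which the phenoxide of 1 displaces bromide from benzyl bromide, and the benzyl ether masks the acidic phenol through the organometallic, hydride and nickel steps until a neutral hydrogenolysis.

Step 2
Reactants: 3 furan-3,4-dicarboxylic acid
Product: 4 cis-oxolane-3,4-dicarboxylic acid (meso, 3R,4S)
Conditions: H2 (50 bar), 5% Rh/Al2O3, AcOH–H2O, 60 °C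
Reagents that add atoms: none
Why: Heterogeneous hydrogenation of the furan ring delivers hydrogen from the catalyst-bound face, so the two carboxyl groups should end up cis on the new oxolane ring, and any trans acid formed by isomerisation is corrected in step 3.

Step 3
Reactants: 4 cis-oxolane-3,4-dicarboxylic acid
Product: 5 cis-3,7-dioxabicyclo[3.3.0]octane-2,4-dione (meso anhydride, 3aR,6aS)
Conditions: Ac2O, reflux, then evaporation
Reagents that add atoms: none
Why: Dehydrative cyclisation through the mixed acetic anhydride closes the five-membered anhydride ring, which can only be cis-fused to the oxolane, so trans diacid, if present, converges on 5 by enolisation of its mixed anhydride.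

Step 4
Reactants: 2 1-(benzyloxy)-4-bromo-2-methoxybenzene; 5 meso anhydride
Product: 8 (3R,4S)-4-[4-(benzyloxy)-3-methoxybenzoyl]oxolane-3-carboxylic acid (cis), via aryllithium 6 (not isolated), via arylzinc triflate 7 (not isolated)
Conditions: 2 (1.6 equiv), n-BuLi, THF, −78 °C; Zn(OTf)2, −78 °C to rt; then 5, [Rh(cod)Cl]2 (4 mol %), TADDOL-PNMe2 phosphoramidite (10 mol %, the enantiomer that delivers the 3R,4S acid), THF, 50 °C; 1 M HCl work-up
Reagents that add atoms: n-butyllithium, [Li]CCCC (lithium of 6 only); zinc triflate, [Zn+2].[O-]S(=O)(=O)C(F)(F)F.[O-]S(=O)(=O)C(F)(F)F (zinc and triflate of 7 only)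
Why: Monovalent rhodium bearing the chiral phosphoramidite inserts into one of the two enantiotopic acyl C–O bonds of 5 to give a trivalent acyl rhodium carboxylate, arylzinc triflate 7 transfers its aryl group to rhodium, and reductive elimination forges the bond from aromatic C1 to carbonyl C7 and releases the zinc carboxylate of 8. The closest known reaction type is the catalytic enantioselective desymmetrising acyl cross-coupling (Negishi type) of bicyclic meso succinic anhydrides with arylzinc reagents made in situ from aryllithiums and Zn(OTf)2. No ring is closed: the temporary anhydride ring is opened and the oxolane ring stays intact. No stereocentre is created, but the two ring-fusion carbons, mirror images in 5, become C8 and C8' of fixed absolute configuration because the ligand directs insertion to the carbonyl on the (S)-configured fusion carbon. The step needs mono-arylation without decarbonylation or epimerisation. The substrate secures the first because the second carbonyl leaves as an inert zinc carboxylate and the aryl ketone is not attacked by the soft arylzinc, while fast transmetallation from the halide-free zinc triflate and the non-basic medium secure the other two.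

Step 5
Reactants: 8 cis keto acid
Product: 9 (3R,4R)-4-[4-(benzyloxy)-3-methoxybenzoyl]oxolane-3-carboxylic acid (trans)
Conditions: NaOH (2.5 equiv), THF–H2O, rt; then 1 M HCl, 0 °C
Reagents that add atoms: none
Why: Base-mediated epimerisation through the aryl ketone enolate, in which only C8 is acidic because C8' sits next to a carboxylate, so C8' keeps the configuration fixed in step 4 while C8 relaxes to the less crowded trans arrangement, and beta-elimination of the oxolane oxygen, the reverse of a 5-endo-trig closure, lacks the orbital overlap to compete.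

Step 6
Reactants: 9 trans keto acid
Product: 10 (3R,4R)-4-{(R)-[4-(benzyloxy)-3-methoxyphenyl](hydroxy)methyl}oxolane-3-carboxylic acid
Conditions: RuCl(p-cymene)[(R,R)-TsDPEN] (1 mol %), HCO2H–Et3N (5:2), DMF, 30 °C
Reagents that add atoms: none
Why: Noyori–Ikariya asymmetric transfer hydrogenation, established for aryl ketones and gamma-aryl gamma-keto acids, in which the (R,R)-TsDPEN ruthenium hydride holds the aryl group under its arene ligand and delivers hydride to the Si face of C7 to set the (R)-carbinol under catalyst control, and because a trans-fused lactone is too strained 10 stays an extractable acid whereas residual cis material lactonises and is removed as a neutral compound.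

Step 7
Reactants: 10 trans hydroxy acid
Product: 11 (R)-[4-(benzyloxy)-3-methoxyphenyl][(3R,4S)-4-(hydroxymethyl)oxolan-3-yl]methanol
Conditions: BH3·THF (3.5 equiv), THF, 0 °C to rt; aqueous work-up
Reagents that add atoms: none
Why: Borane reduces the carboxylic acid through its acyloxyborane without touching ethers or arenes, and no stereocentre is involved since the carbinol is merely held as a borate until work-up (the descriptor at C8' changes by priority only).

Step 8
Reactants: 11 diol
Product: 12 (R)-[4-(benzyloxy)-3-methoxyphenyl][(3R,4R)-4-(bromomethyl)oxolan-3-yl]methanol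
Conditions: CBr4 (1.1 equiv), PPh3 (1.15 equiv), CH2Cl2, −20 to 0 °C
Reagents that add atoms: carbon tetrabromide, BrC(Br)(Br)Br
Why: Appel bromination, in which the unhindered primary hydroxyl forms the alkoxyphosphonium salt and is displaced by bromide (SN2) faster than the secondary carbinol flanked by a ring carbon and an aryl group, while the trans disposition of the two arms blocks ether formation between them.

Step 9
Reactants: 12 bromo alcohol; 2 1-(benzyloxy)-4-bromo-2-methoxybenzene
Product: 13 (R)-[4-(benzyloxy)-3-methoxyphenyl]{(3R,4R)-4-[4-(benzyloxy)-3-methoxybenzyl]oxolan-3-yl}methanol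
Conditions: NiI2 (10 mol %), 4,4'-dimethoxy-2,2'-bipyridine (10 mol %), NaI (25 mol %), pyridine (10 mol %), Zn (2 equiv), DMPU, 60 °C
Reagents that add atoms: none
Why: Nickel-catalysed reductive cross-electrophile coupling of an aryl bromide with a primary alkyl bromide, in which zerovalent nickel adds the aryl bromide, the primary radical from 12 is captured by the aryl nickel species and reductive elimination forms the C7'–aryl bond under non-basic conditions that tolerate the free hydroxyl, with no stereocentre touched because the radical sits on the exocyclic CH2.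

Step 10
Reactants: 13 dibenzyl ether
Product: 14 4-[(R)-hydroxy{(3R,4R)-4-[(4-hydroxy-3-methoxyphenyl)methyl]oxolan-3-yl}methyl]-2-methoxyphenol (target)
Conditions: H2 (1 atm), 10% Pd/C, EtOAc–EtOH, rt, stopped at consumption of 13
Reagents that add atoms: none
Why: Hydrogenolysis of aryl benzyl ethers over Pd/C in neutral solvent is much faster than cleavage of a secondary benzylic C–OH bond, so C7 should keep its oxygen and its configuration.

Compound list
1 | 4-bromo-2-methoxyphenol | COc1cc(Br)ccc1O | starting material
2 | 1-(benzyloxy)-4-bromo-2-methoxybenzene | COc1cc(Br)ccc1OCc1ccccc1 | intermediate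
3 | furan-3,4-dicarboxylic acid | OC(=O)c1cocc1C(O)=O | starting material
4 | cis-oxolane-3,4-dicarboxylic acid (meso) | OC(=O)[C@H]1COC[C@H]1C(O)=O | intermediate
5 | cis-3,7-dioxabicyclo[3.3.0]octane-2,4-dione (meso anhydride) | O=C2[C@H]1COC[C@H]1C(=O)O2 | intermediate
6 | [4-(benzyloxy)-3-methoxyphenyl]lithium | COc1cc([Li])ccc1OCc1ccccc1 | intermediate
7 | [4-(benzyloxy)-3-methoxyphenyl]zinc triflate | COc1cc([Zn]OS(=O)(=O)C(F)(F)F)ccc1OCc1ccccc1 | intermediate
8 | (3R,4S)-4-[4-(benzyloxy)-3-methoxybenzoyl]oxolane-3-carboxylic acid (cis) | OC(=O)[C@H]1COC[C@H]1C(=O)c1ccc(OCc2ccccc2)c(OC)c1 | intermediate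
9 | (3R,4R)-4-[4-(benzyloxy)-3-methoxybenzoyl]oxolane-3-carboxylic acid (trans) | OC(=O)[C@H]1COC[C@@H]1C(=O)c1ccc(OCc2ccccc2)c(OC)c1 | intermediate
10 | (3R,4R)-4-{(R)-[4-(benzyloxy)-3-methoxyphenyl](hydroxy)methyl}oxolane-3-carboxylic acid | OC(=O)[C@H]1COC[C@@H]1[C@@H](O)c1ccc(OCc2ccccc2)c(OC)c1 | intermediate
11 | (R)-[4-(benzyloxy)-3-methoxyphenyl][(3R,4S)-4-(hydroxymethyl)oxolan-3-yl]methanol | OC[C@H]1COC[C@@H]1[C@@H](O)c1ccc(OCc2ccccc2)c(OC)c1 | intermediate
12 | (R)-[4-(benzyloxy)-3-methoxyphenyl][(3R,4R)-4-(bromomethyl)oxolan-3-yl]methanol | BrC[C@H]1COC[C@@H]1[C@@H](O)c1ccc(OCc2ccccc2)c(OC)c1 | intermediate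
13 | (R)-[4-(benzyloxy)-3-methoxyphenyl]{(3R,4R)-4-[4-(benzyloxy)-3-methoxybenzyl]oxolan-3-yl}methanol | COc1cc(C[C@H]2COC[C@@H]2[C@@H](O)c2ccc(OCc3ccccc3)c(OC)c2)ccc1OCc1ccccc1 | intermediate
14 | 4-[(R)-hydroxy{(3R,4R)-4-[(4-hydroxy-3-methoxyphenyl)methyl]oxolan-3-yl}methyl]-2-methoxyphenol | COc1cc(C[C@H]2COC[C@@H]2[C@@H](O)c2ccc(O)c(OC)c2)ccc1O | target

Total step count: 10. Longest linear sequence: 9 (steps 2 to 10, from 3).

Steps most likely to fail

Step 4. The catalyst may discriminate poorly between the two enantiotopic carbonyl groups. Oxidative addition may be slow if the oxolane oxygen ties up rhodium, and the acyl rhodium may lose CO. The fallback sets out from 5 and comes back at 9.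
- The symmetry is first broken without a metal, by quinidine-mediated methanolysis of 5 (MeOH, toluene, −55 °C; quinine if the opposite sense is found). This gives the cis hemiester (3S,4R)-4-(methoxycarbonyl)oxolane-3-carboxylic acid F1.
- Oxalyl chloride with catalytic DMF converts F1 into methyl (3R,4S)-4-(chlorocarbonyl)oxolane-3-carboxylate F2.
- Negishi acylation of arylzinc 7 (made as in step 4) under Pd(PPh3)4 forms the same aryl–C7 bond and gives methyl (3R,4S)-4-[4-(benzyloxy)-3-methoxybenzoyl]oxolane-3-carboxylate F3.
- LiOH in aqueous THF then saponifies the ester and epimerises the far more acidic C8 in one operation to give 9.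

Step 9. Dimerisation or reduction of the alkyl bromide may outrun cross-coupling with the electron-rich aryl bromide. Beta-hydride elimination from the alkyl nickel species and interference by the free hydroxyl are also possible. The fallback sets out from 12 and comes back at 13, and replaces the radical coupling by a polar one.
- TBSOTf and 2,6-lutidine give the silyl ether tert-butyl{(R)-[4-(benzyloxy)-3-methoxyphenyl][(3R,4R)-4-(bromomethyl)oxolan-3-yl]methoxy}dimethylsilane F4.
- Magnesium in THF turns 2 into [4-(benzyloxy)-3-methoxyphenyl]magnesium bromide F5.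
- Copper-catalysed Grignard–alkyl halide coupling (Li2CuCl4, THF–NMP, 0 °C) joins the two to the silyl ether of 13, tert-butyl[(R)-[4-(benzyloxy)-3-methoxyphenyl]{(3R,4R)-4-[4-(benzyloxy)-3-methoxybenzyl]oxolan-3-yl}methoxy]dimethylsilane F6.
- Bu4NF in THF releases 13.

Step 6. Facial selectivity may be poor if the resident centre C8 and the catalyst are mismatched, and material may drain into the cis series through amine-mediated epimerisation during a slow reduction. The fallback sets out from 9 and comes back at 11.
- MeI and KHCO3 in DMF give methyl (3R,4R)-4-[4-(benzyloxy)-3-methoxybenzoyl]oxolane-3-carboxylate F7.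
- Corey–Bakshi–Shibata reduction (the appropriate Me-CBS oxazaborolidine enantiomer, BH3·SMe2, THF, −20 °C, non-basic) should set the (R)-carbinol in methyl (3R,4R)-4-{(R)-[4-(benzyloxy)-3-methoxyphenyl](hydroxy)methyl}oxolane-3-carboxylate F8.
- LiBH4 in THF reduces the ester to diol 11.

Further compounds
F1 | step 4 | (3S,4R)-4-(methoxycarbonyl)oxolane-3-carboxylic acid | COC(=O)[C@H]1COC[C@H]1C(O)=O
F2 | step 4 | methyl (3R,4S)-4-(chlorocarbonyl)oxolane-3-carboxylate | COC(=O)[C@H]1COC[C@H]1C(Cl)=O
F3 | step 4 | methyl (3R,4S)-4-[4-(benzyloxy)-3-methoxybenzoyl]oxolane-3-carboxylate | COC(=O)[C@H]1COC[C@H]1C(=O)c1ccc(OCc2ccccc2)c(OC)c1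
F4 | step 9 | tert-butyl{(R)-[4-(benzyloxy)-3-methoxyphenyl][(3R,4R)-4-(bromomethyl)oxolan-3-yl]methoxy}dimethylsilane | BrC[C@H]1COC[C@@H]1[C@@H](O[Si](C)(C)C(C)(C)C)c1ccc(OCc2ccccc2)c(OC)c1
F5 | step 9 | [4-(benzyloxy)-3-methoxyphenyl]magnesium bromide | COc1cc([Mg]Br)ccc1OCc1ccccc1
F6 | step 9 | tert-butyl[(R)-[4-(benzyloxy)-3-methoxyphenyl]{(3R,4R)-4-[4-(benzyloxy)-3-methoxybenzyl]oxolan-3-yl}methoxy]dimethylsilane | COc1cc(C[C@H]2COC[C@@H]2[C@@H](O[Si](C)(C)C(C)(C)C)c2ccc(OCc3ccccc3)c(OC)c2)ccc1OCc1ccccc1
F7 | step 6 | methyl (3R,4R)-4-[4-(benzyloxy)-3-methoxybenzoyl]oxolane-3-carboxylate | COC(=O)[C@H]1COC[C@@H]1C(=O)c1ccc(OCc2ccccc2)c(OC)c1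
F8 | step 6 | methyl (3R,4R)-4-{(R)-[4-(benzyloxy)-3-methoxyphenyl](hydroxy)methyl}oxolane-3-carboxylate | COC(=O)[C@H]1COC[C@@H]1[C@@H](O)c1ccc(OCc2ccccc2)c(OC)c1
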